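**Plan**

- Retrosynthesis: the benzyl ether and the diphenylmethylene ketal come off last. Before that the two C3–O bonds are cut (the O-methyl, then the C3 hydroxyl), then the C2–C3 bond of ring C, then the diazo group, the O1–CH2 ether bond and the ketal. This leads back to a symmetric acetophenone and a ring B benzyl bromide.
- Enabling feature: C2 of ring C is a benzylic carbon (it carries ring B) that is also bonded to the ring oxygen O1. With ring C open at C2–C3 it is the CH2 of an aryl benzyl ether, and its C–H bonds are doubly activated toward a carbene generated at C3 next to the C4 carbonyl.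
- Forward: ring A is completed first (para-hydroxylation of the acetophenone, dioxole ring across O5 and O6). Ring B is attached through O1 as its benzyl bromide, the acetyl group is turned into the diazoketone, and ring C closes last by C–H insertion. C3 is then hydroxylated and methylated, and the protecting groups are hydrogenolysed.
- Stereochemistry: C2 comes from the chiral dirhodium catalyst, which selects one of the two enantiotopic benzylic hydrogens. C3 comes from the substrate: the enolate is hydroxylated anti to the C2 aryl group (2,3-trans; 2R,3R in the target).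

Key step: step 8

Assumption: Rh2(PTTL)4 is taken to differentiate the two benzylic hydrogens in the insertion, so that one of its enantiomers delivers the 2S flavanone selectively.

**Route**

Step 1
Reactants: 1 2',6'-dihydroxy-4'-methoxyacetophenone
Product: 3 1-(2,3,6-trihydroxy-4-methoxyphenyl)ethanone, via aryl potassium sulfate 2 (not isolated)
Conditions: K2S2O8, aq KOH, 0 °C to rt, N2; then aq HCl, 90 °C
Reagents that add atoms: potassium peroxodisulfate, [K+].[K+].[O-]S(=O)(=O)OOS(=O)(=O)[O-]
Why: Elbs persulfate oxidation: the phenolate of 1 attacks peroxodisulfate through the ring carbon para to a phenolic oxygen (C3' and C5' are equivalent by symmetry), and acid hydrolysis of the aryl sulfate 2 unmasks the new hydroxyl without touching the methyl ether or the ketone.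

Step 2
Reactants: 3 1-(2,3,6-trihydroxy-4-methoxyphenyl)ethanone; 4 dichlorodiphenylmethane
Product: 5 1-(5-hydroxy-7-methoxy-2,2-diphenyl-1,3-benzodioxol-4-yl)ethanone
Conditions: Ph2CCl2, Ph2O, 175 °C, N2
Reagents that add atoms: dichlorodiphenylmethane (compound 4), ClC(Cl)(c1ccccc1)c1ccccc1
Why: Catechol ketalisation by double substitution at the geminal dichloride: only the vicinal 2',3'-hydroxyls can close the five-membered 1,3-dioxole, so the chelated 6'-hydroxyl stays free for the later etherification.

Step 3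
Reactants: 6 3-hydroxy-4,5-dimethoxybenzaldehyde
Product: 7 3-(benzyloxy)-4,5-dimethoxybenzaldehyde
Conditions: BnBr, K2CO3, DMF, rt
Reagents that add atoms: benzyl bromide, BrCc1ccccc1
Why: Williamson ether synthesis on the only phenol of 6; the aldehyde is inert to carbonate.

Step 4
Reactants: 7 3-(benzyloxy)-4,5-dimethoxybenzaldehyde
Product: 8 [3-(benzyloxy)-4,5-dimethoxyphenyl]methanol
Conditions: NaBH4, MeOH, 0 °C
Reagents that add atoms: none
Why: Borohydride reduction of the aryl aldehyde to the benzylic alcohol; the benzyl and methyl ethers are untouched.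

Step 5
Reactants: 8 [3-(benzyloxy)-4,5-dimethoxyphenyl]methanol
Product: 9 1-(benzyloxy)-5-(bromomethyl)-2,3-dimethoxybenzene
Conditions: PBr3, CH2Cl2, 0 °C
Reagents that add atoms: phosphorus tribromide, BrP(Br)Br
Why: Bromination of a primary benzylic alcohol with PBr3 via the phosphite ester and bromide substitution; the aryl ethers tolerate the brief cold exposure.

Step 6
Reactants: 5 1-(5-hydroxy-7-methoxy-2,2-diphenyl-1,3-benzodioxol-4-yl)ethanone; 9 1-(benzyloxy)-5-(bromomethyl)-2,3-dimethoxybenzene
Product: 10 1-{5-[3-(benzyloxy)-4,5-dimethoxybenzyloxy]-7-methoxy-2,2-diphenyl-1,3-benzodioxol-4-yl}ethanone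
Conditions: K2CO3, DMF, 60 °C
Reagents that add atoms: none
Why: Williamson ether synthesis: the chelated but acidic ortho-hydroxyketone phenoxide displaces the reactive benzylic bromide, and the ketal, ketone and ethers are stable to K2CO3.

Step 7
Reactants: 10 1-{5-[3-(benzyloxy)-4,5-dimethoxybenzyloxy]-7-methoxy-2,2-diphenyl-1,3-benzodioxol-4-yl}ethanone
Product: 13 2-diazo-1-{5-[3-(benzyloxy)-4,5-dimethoxybenzyloxy]-7-methoxy-2,2-diphenyl-1,3-benzodioxol-4-yl}ethanone, via lithium enolate 11 (not isolated), via trifluoroacetyl diketone 12 (not isolated)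
Conditions: LiN(SiMe3)2, THF, −78 °C; CF3CO2CH2CF3, −78 °C; aq HCl work-up; then 4-AcNHC6H4SO2N3, Et3N, H2O (1 equiv), MeCN, rt
Reagents that add atoms: 4-acetamidobenzenesulfonyl azide, CC(=O)Nc1ccc(cc1)S(=O)(=O)N=[N+]=[N-] (the two diazo nitrogens); 2,2,2-trifluoroethyl trifluoroacetate, O=C(OCC(F)(F)F)C(F)(F)F (its trifluoroacetyl group is carried by 12 only and is lost again)
Why: Detrifluoroacetylative Regitz-type diazo transfer: Claisen trifluoroacetylation of the methyl ketone enolate 11 gives the activated 1,3-diketone 12, which accepts the diazo group from the sulfonyl azide and loses the trifluoroacetyl group to the sulfonamide, so the acid-sensitive ortho-alkoxy diazoketone is made under basic conditions throughout.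

Step 8
Reactants: 13 2-diazo-1-{5-[3-(benzyloxy)-4,5-dimethoxybenzyloxy]-7-methoxy-2,2-diphenyl-1,3-benzodioxol-4-yl}ethanone
Product: 14 (2S)-2-[3-(benzyloxy)-4,5-dimethoxyphenyl]-7-methoxy-5,6-(diphenylmethylenedioxy)chroman-4-one
Conditions: the appropriate enantiomer of Rh2(PTTL)4 [dirhodium tetrakis(N-phthaloyl-tert-leucinate)] (1 mol %), toluene, 0 °C, slow addition of 13 at high dilution
Reagents that add atoms: none
Why: Rh2(PTTL)4 (divalent rhodium) expels dinitrogen from 13 and gives an electrophilic rhodium carbene at C3, which inserts into one C–H bond of the ArO–CH2–Ar methylene through a concerted three-centre transition state with hydride-transfer character, so that the C2–C3 bond forms and the hydrogen ends up on C3. The closest known reaction type is the dirhodium carboxylate-catalysed intramolecular C–H insertion of ortho-alkoxyaryl diazomethyl ketones, which gives 2-substituted chroman-4-ones. Ring C closes as a six-membered ring by 1,6-insertion, the carbene carbon bonding to the sixth atom of the chain C3–C4–C4a–C8a–O1–C2. The C2 stereocentre is set by the catalyst: the phthalimido walls of the chiral carboxylate ligands differentiate the two enantiotopic benzylic hydrogens, and whichever catalyst enantiomer gives the 2S product is taken. The step needs chemoselectivity for insertion over oxonium ylide formation followed by 1,2-shift; the C–H bond is activated twice over (ether oxygen, electron-rich ring B), the ether oxygen is a weakly basic vinylogous ester oxygen, the acetal oxygen on the other flank of the carbene is shielded by its geminal phenyl groups and offers no C–H bond, and the bulky carboxylate catalyst is chosen for its low tendency to form ylides. Slow addition of 13 at high dilution suppresses carbene dimerisation.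

Step 9
Reactants: 14 (2S)-2-[3-(benzyloxy)-4,5-dimethoxyphenyl]-7-methoxy-5,6-(diphenylmethylenedioxy)chroman-4-one
Product: 16 (2R,3R)-2-[3-(benzyloxy)-4,5-dimethoxyphenyl]-3-hydroxy-7-methoxy-5,6-(diphenylmethylenedioxy)chroman-4-one, via lithium enolate 15 (not isolated)
Conditions: LiN(iPr)2, THF, −78 °C; then dimethyldioxirane (acetone solution), −78 °C; AcOH quench
Reagents that add atoms: dimethyldioxirane, CC1(C)OO1
Why: Electrophilic α-hydroxylation of an enolate by dimethyldioxirane: the kinetic lithium enolate 15 is attacked at C3 on the face opposite the C2 aryl group, giving the 2,3-trans ketol (the more stable diastereomer, both substituents equatorial), and the low temperature keeps the enolate from expelling the ring A phenoxide.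

Step 10
Reactants: 16 (2R,3R)-2-[3-(benzyloxy)-4,5-dimethoxyphenyl]-3-hydroxy-7-methoxy-5,6-(diphenylmethylenedioxy)chroman-4-one
Product: 17 (2R,3R)-2-[3-(benzyloxy)-4,5-dimethoxyphenyl]-3,7-dimethoxy-5,6-(diphenylmethylenedioxy)chroman-4-one
Conditions: Me3OBF4, 1,8-bis(dimethylamino)naphthalene, 4 Å molecular sieves, CH2Cl2, 0 °C to rt
Reagents that add atoms: trimethyloxonium tetrafluoroborate, C[O+](C)C.F[B-](F)(F)F
Why: O-Methylation with a Meerwein salt buffered by a non-nucleophilic amine base: the secondary hydroxyl is alkylated without forming the enolate, so neither C3 nor C2 can epimerise and the ketol is not oxidised to the flavonol.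

Step 11
Reactants: 17 (2R,3R)-2-[3-(benzyloxy)-4,5-dimethoxyphenyl]-3,7-dimethoxy-5,6-(diphenylmethylenedioxy)chroman-4-one
Product: 18 (2R,3R)-5,6-dihydroxy-2-(3-hydroxy-4,5-dimethoxyphenyl)-3,7-dimethoxychroman-4-one
Conditions: H2 (1 atm), Pd/C (10% palladium on carbon), THF/MeOH, rt
Reagents that add atoms: none
Why: Catalytic hydrogenolysis cleaves the benzyl ether (to toluene) and the doubly benzylic diphenylmethylene ketal (to diphenylmethane) in one operation, while the aryl ketone, the C3 methyl ether and the C2–O1 bond of a chromanone normally survive these mild conditions.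

**Compound list**

1 | 2',6'-dihydroxy-4'-methoxyacetophenone | COc1cc(O)c(C(C)=O)c(O)c1 | starting material
2 | potassium 3-acetyl-2,4-dihydroxy-6-methoxyphenyl sulfate | COc1cc(O)c(C(C)=O)c(O)c1OS(=O)(=O)[O-].[K+] | intermediate
3 | 1-(2,3,6-trihydroxy-4-methoxyphenyl)ethanone | COc1cc(O)c(C(C)=O)c(O)c1O | intermediate
4 | dichlorodiphenylmethane | ClC(Cl)(c1ccccc1)c1ccccc1 | starting material
5 | 1-(5-hydroxy-7-methoxy-2,2-diphenyl-1,3-benzodioxol-4-yl)ethanone | COc1cc(O)c(C(C)=O)c2OC(c3ccccc3)(c3ccccc3)Oc12 | intermediate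
6 | 3-hydroxy-4,5-dimethoxybenzaldehyde | COc1cc(C=O)cc(O)c1OC | starting material
7 | 3-(benzyloxy)-4,5-dimethoxybenzaldehyde | COc1cc(C=O)cc(OCc2ccccc2)c1OC | intermediate
8 | [3-(benzyloxy)-4,5-dimethoxyphenyl]methanol | COc1cc(CO)cc(OCc2ccccc2)c1OC | intermediate
9 | 1-(benzyloxy)-5-(bromomethyl)-2,3-dimethoxybenzene | COc1cc(CBr)cc(OCc2ccccc2)c1OC | intermediate
10 | 1-{5-[3-(benzyloxy)-4,5-dimethoxybenzyloxy]-7-methoxy-2,2-diphenyl-1,3-benzodioxol-4-yl}ethanone | COc1cc(OCc2cc(OCc3ccccc3)c(OC)c(OC)c2)c(C(C)=O)c2OC(c3ccccc3)(c3ccccc3)Oc12 | intermediate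
11 | lithium enolate of 10 (lithium 1-aryl-ethen-1-olate) | COc1cc(OCc2cc(OCc3ccccc3)c(OC)c(OC)c2)c(C(=C)[O-])c2OC(c3ccccc3)(c3ccccc3)Oc12.[Li+] | intermediate
12 | 4,4,4-trifluoro-1-{5-[3-(benzyloxy)-4,5-dimethoxybenzyloxy]-7-methoxy-2,2-diphenyl-1,3-benzodioxol-4-yl}butane-1,3-dione | COc1cc(OCc2cc(OCc3ccccc3)c(OC)c(OC)c2)c(C(=O)CC(=O)C(F)(F)F)c2OC(c3ccccc3)(c3ccccc3)Oc12 | intermediate
13 | 2-diazo-1-{5-[3-(benzyloxy)-4,5-dimethoxybenzyloxy]-7-methoxy-2,2-diphenyl-1,3-benzodioxol-4-yl}ethanone | COc1cc(OCc2cc(OCc3ccccc3)c(OC)c(OC)c2)c(C(=O)C=[N+]=[N-])c2OC(c3ccccc3)(c3ccccc3)Oc12 | intermediate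
14 | (2S)-2-[3-(benzyloxy)-4,5-dimethoxyphenyl]-7-methoxy-5,6-(diphenylmethylenedioxy)chroman-4-one | COc1cc2c(c3OC(c4ccccc4)(c4ccccc4)Oc13)C(=O)C[C@@H](c1cc(OCc3ccccc3)c(OC)c(OC)c1)O2 | intermediate
15 | lithium enolate of 14 (lithium (2S)-2H-chromen-4-olate) | COc1cc2c(c3OC(c4ccccc4)(c4ccccc4)Oc13)C([O-])=C[C@@H](c1cc(OCc3ccccc3)c(OC)c(OC)c1)O2.[Li+] | intermediate
16 | (2R,3R)-2-[3-(benzyloxy)-4,5-dimethoxyphenyl]-3-hydroxy-7-methoxy-5,6-(diphenylmethylenedioxy)chroman-4-one (2,3-trans) | COc1cc2c(c3OC(c4ccccc4)(c4ccccc4)Oc13)C(=O)[C@H](O)[C@@H](c1cc(OCc3ccccc3)c(OC)c(OC)c1)O2 | intermediate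
17 | (2R,3R)-2-[3-(benzyloxy)-4,5-dimethoxyphenyl]-3,7-dimethoxy-5,6-(diphenylmethylenedioxy)chroman-4-one | COc1cc2c(c3OC(c4ccccc4)(c4ccccc4)Oc13)C(=O)[C@H](OC)[C@@H](c1cc(OCc3ccccc3)c(OC)c(OC)c1)O2 | intermediate
18 | (2R,3R)-5,6-dihydroxy-2-(3-hydroxy-4,5-dimethoxyphenyl)-3,7-dimethoxychroman-4-one | COc1cc2c(c(O)c1O)C(=O)[C@H](OC)[C@@H](c1cc(O)c(OC)c(OC)c1)O2 | target

**Count**

Total steps: 11.
Longest linear sequence: 9 steps (6 to 18 through steps 3, 4, 5, 6, 7, 8, 9, 10, 11); the ring A branch from 1 joins at step 6.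

**Steps most likely to fail**

Step 8 (C–H insertion). The carbene may be captured by the benzyl ether oxygen or by the acetal oxygen (oxonium ylide formation followed by 1,2-shift), or the two benzylic hydrogens may not be differentiated well enough. The fallback leaves carbene chemistry and sets out from ketone 5 and aldehyde 7.
- Claisen–Schmidt condensation (KOH, EtOH, rt) should give (E)-3-[3-(benzyloxy)-4,5-dimethoxyphenyl]-1-(5-hydroxy-7-methoxy-2,2-diphenyl-1,3-benzodioxol-4-yl)prop-2-en-1-one F1.
- NaOAc in refluxing EtOH should close it by intramolecular oxa-Michael addition to racemic 2-[3-(benzyloxy)-4,5-dimethoxyphenyl]-7-methoxy-5,6-(diphenylmethylenedioxy)chroman-4-one F2.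
- Kinetic resolution by asymmetric transfer hydrogenation follows, with Cp*RhCl(TsDPEN), the chloro(pentamethylcyclopentadienyl)rhodium complex of N-tosyl-1,2-diphenylethylenediamine (trivalent rhodium), and HCO2H/Et3N. The ligand antipode that reduces the 2R ketone faster is used. It should convert the unwanted enantiomer into (2R,4R)-2-[3-(benzyloxy)-4,5-dimethoxyphenyl]-7-methoxy-5,6-(diphenylmethylenedioxy)chroman-4-ol F3, which is removed by chromatography.
- The 2S ketone is left behind, and the route is rejoined at 14.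

Step 9 (C3 hydroxylation). The enolate may expel the ring A phenoxide (retro-oxa-Michael opening to the chalcone), which would erode the C2 configuration on reclosure, or the oxidant may not discriminate the two faces well. The fallback sets out from 14.
- Soft enolisation with Me3SiOTf and Et3N (CH2Cl2, 0 °C), which never generates a free metal enolate, should give (2S)-2-[3-(benzyloxy)-4,5-dimethoxyphenyl]-7-methoxy-5,6-(diphenylmethylenedioxy)-4-(trimethylsilyloxy)-2H-chromene F4.
- Epoxidation with dimethyldioxirane (acetone/CH2Cl2, −40 °C) anti to the C2 aryl group should give 2-[3-(benzyloxy)-4,5-dimethoxyphenyl]-3,4-epoxy-7-methoxy-5,6-(diphenylmethylenedioxy)-4-(trimethylsilyloxy)chroman F5, with the oxirane oxygen trans to the aryl group.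
- Mild acid (citric acid, MeOH) opens the epoxide with loss of the silyl group (Rubottom oxidation), and the route is rejoined at 16.

Step 1 (persulfate oxidation). Conversion may be low and the electron-rich diphenol may be over-oxidised (quinone formation, polymeric material), so that little hydroquinone sulfate forms. The fallback sets out from 1.
- Duff formylation (hexamethylenetetramine, CF3CO2H, 80 °C; then aq HCl) at the equivalent C3'/C5' position should give 3-acetyl-2,4-dihydroxy-6-methoxybenzaldehyde F6.
- Dakin oxidation (H2O2, aq NaOH, 0 °C to rt; then acid) converts the formyl group ortho to the hydroxyl into a hydroxyl group by aryl migration and hydrolysis of the formate, and the route is rejoined at 3.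

**Further compounds**

F1 | step 8 | (E)-3-[3-(benzyloxy)-4,5-dimethoxyphenyl]-1-(5-hydroxy-7-methoxy-2,2-diphenyl-1,3-benzodioxol-4-yl)prop-2-en-1-one | COc1cc(O)c(C(=O)/C=C/c2cc(OCc3ccccc3)c(OC)c(OC)c2)c2OC(c3ccccc3)(c3ccccc3)Oc12
F2 | step 8 | racemic 2-[3-(benzyloxy)-4,5-dimethoxyphenyl]-7-methoxy-5,6-(diphenylmethylenedioxy)chroman-4-one | COc1cc2c(c3OC(c4ccccc4)(c4ccccc4)Oc13)C(=O)CC(c1cc(OCc3ccccc3)c(OC)c(OC)c1)O2
F3 | step 8 | (2R,4R)-2-[3-(benzyloxy)-4,5-dimethoxyphenyl]-7-methoxy-5,6-(diphenylmethylenedioxy)chroman-4-ol (2,4-cis) | COc1cc2c(c3OC(c4ccccc4)(c4ccccc4)Oc13)[C@H](O)C[C@H](c1cc(OCc3ccccc3)c(OC)c(OC)c1)O2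
F4 | step 9 | (2S)-2-[3-(benzyloxy)-4,5-dimethoxyphenyl]-7-methoxy-5,6-(diphenylmethylenedioxy)-4-(trimethylsilyloxy)-2H-chromene | COc1cc2c(c3OC(c4ccccc4)(c4ccccc4)Oc13)C(O[Si](C)(C)C)=C[C@@H](c1cc(OCc3ccccc3)c(OC)c(OC)c1)O2
F5 | step 9 | 2-[3-(benzyloxy)-4,5-dimethoxyphenyl]-3,4-epoxy-7-methoxy-5,6-(diphenylmethylenedioxy)-4-(trimethylsilyloxy)chroman, oxirane oxygen trans to the C2 aryl group | COc1cc2c(c3OC(c4ccccc4)(c4ccccc4)Oc13)[C@]1(O[Si](C)(C)C)O[C@@H]1[C@@H](c1cc(OCc3ccccc3)c(OC)c(OC)c1)O2
F6 | step 1 | 3-acetyl-2,4-dihydroxy-6-methoxybenzaldehyde | COc1cc(O)c(C(C)=O)c(O)c1C=O
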